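Late in the alder run target stops moving, and this stop is the subject of the examination. Alder is the flask asked about, followed so far; ash is the same charge run colder.

| setting | alder | ash | flask |
|---|---|---|---|
| starting material | 0.13 M | 0.13 M | 0.13 M |
| free catalyst | 20 mM | 20 mM | 20 mM |
| temperature | 25 °C | 20 °C | 25 °C |
| remark | the very flask that is asked about, followed so far | run made earlier |  |
| time |  |  | 8.0 d |

| run | time / h | target / % | starting material / % |
|---|---|---|---|
| alder | 15.0 | 31 | 41 |
| alder | 50.0 | 32 | 12 |
| alder | 96.0 | 28 | 1 |
| alder | 144 | 25 | 0 |
| alder | 192 | 24 | 0 |
| ash | 15.0 | 30 | 58 |
| ash | 50.0 | 41 | 21 |
| ash | 96.0 | 31 | 5 |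
| ash | 144 | 25 | 3 |
| ash | 192 | 19 | 0 |

(readings scatter by 2 percentage points)

- south-east: at 8.0 d raise the temperature by 10 K, then wait 2.5 d
- north-west: change nothing and wait 2.5 d more
- west: at 8.0 d add free catalyst, 100% of the amount charged, then wait 2.5 d
- east: at 8.0 d take out 90% of the target then present, then wait 2.5 d

- target taken out counts as made
- the numbers in the tables scatter by 2 percentage points (one standard deviation)
- additions bring no volume worth counting

1. target, in percent of the starting material first charged, at 8.0 d
2. the remedy with the largest gain of target, or "none" below 2 percentage points (south-east / north-west / west / east / none)
3. target present, with what was taken out counted in, in percent of the starting material first charged, after west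
4. target present, with what was taken out counted in, in percent of the starting material first charged, after east

What do the last alder readings say? Starting material reads 0% at 144 h and 0% at 192 h, while target reads 25%, then 24%, a step inside the scatter of 2 percentage points. So I replace the tail of the curve by its mean, 24.5%, and call it s, the resting share: the part of everything charged that stands as target once starting material reads zero and target stops moving. The error of that mean is 1.4 points.

Is the stop a balance or a loss that died? The readings prove neither, but I read a balance with something unseen (thermodynamic control), since colder ash ends lower than alder, at 19%.

What does s give for alder? My reckoning puts target at s at 8.0 d and, reading the stop as a balance, also after waiting or after west. For east, 90% of s leaves the flask and what remains of the charge rests again at the share s. The wait of 2.5 d exceeds the 48.0 h between the alder readings of 28% and 25%. That makes 41.1% in all.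

And heating? Let r be the ratio of non-target to target at rest: 3.08 in alder, and Q the same ratio from the last ash reading, 4.26. With ln r taken as straight in temperature, 10 K is two gaps of the size between ash and alder, so my reckoning rests target near 38.3%.

Where is this weakest? Ash went from 25% to 19% over its last two readings, so Q, read at its end, is probably too small and that heating figure too low. I still commit to east, with a gain of 17 points against 14 points, though narrowly.

The forecast stands near my reckoning at the present value and parts from it after that: it gives 24%, none as the choice, 11% after west and 23.8% after east, reading “catalyst-driven decay, with the catalyst dying within days”.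

The flask gives 24.3%, 22.8% after west and 40.1% after east, and its best remedy is south-east, gaining 20 points against 16 points for east, so my order was wrong. The step between target and isomer of the product, taken alone with both ways together, relaxes with a half-life of 12.0 h, short against 8.0 d. Used once more, s on the 78.1% of the charge left in the flask after east gives 19.1%; the flask holds 18.2% there as target.

    catalyst intermediate ⇌ free catalyst + target (K = 0.0590 M, k = 1.50 h⁻¹, Ea = 99.0 kJ mol⁻¹, ΔH = −55.0 kJ mol⁻¹)
    target ⇌ isomer of the product (K = 2.90, k = 0.0430 h⁻¹, Ea = 108 kJ mol⁻¹, ΔH = −80.0 kJ mol⁻¹)
    starting material + free catalyst → catalyst intermediate (k = 4.20 M⁻¹ h⁻¹, Ea = 69.0 kJ mol⁻¹)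
    (constants at 25 °C)

For the neighbour flask read at 3.0 d, s says 24.5%. The computed flask holds 29.4%, which is 4.9 points higher, with 3.33% of the starting material still there.

The numbers in the tables were computed on assumed constants; noise was put on by code.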